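**Plan**
1. Locants: ring B (saturated) is C1–C4, with C1 carrying C20H2–O and C4 carrying the side-chain methine C11; ring A (arene) is C5–C10, with CO2H on C6, O on C8 and C9/C10 as fusion carbons.
2. Cuts, in order: the two O-acetyl groups and the ether/ester methyl groups; the ring-B bond C3–C4 together with C11–H; C1–H/C20–O; then C9–C1 and C10–C4, back to methyl 5-bromovanillate and two alkenylboronates.
3. Enabling feature: C4 is benzylic to ring A and vicinal to the C11 methine, and C3 sits on the ortho arm at C9. A C4=C11 (E)-styrene on C10 plus a C3–Br therefore lets one copper-hydride addition/alkylation close ring B and set C4 and C11 together.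
4. Forward: side-chain alkyne, (E)-alkenylboronate, coupling at C10; triflation and coupling at C9; hydroboration to set C1; silyl and bromide adjustment; ring B closed last; deprotection and acetylation.
5. Stereochemistry: C1 from ligand-controlled cobalt-catalysed hydroboration; C4/C11 relative configuration from syn Cu–H addition to the geometrically pure (E)-alkene with retentive alkylation, absolute sense from the bisphosphine ligand.

Key step: step 12

Assumption: in step 8 the ligand antipode is written by analogy with simpler alkenes; there and in step 12, the antipode that gives the stated sense ((R) at C1 in step 8; copper to the Si face of C4 and hydride to the Re face of C11 in step 12) is the one used.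

**Route**

Step 1
Reactants: 1 5-bromo-2-methylpent-2-ene; 2 lithium acetylide (used as its ethylenediamine complex)
Product: 3 6-methylhept-5-en-1-yne
Conditions: DMSO, 10 °C to rt
Reagents that add atoms: none
Why: Acetylide alkylation (SN2) of a primary homoallylic bromide should give the terminal alkyne; no stereocentre is formed.

Step 2
Reactants: 3 6-methylhept-5-en-1-yne
Product: 4 (E)-2-(2,6-dimethylhepta-1,5-dien-1-yl)-4,4,5,5-tetramethyl-1,3,2-dioxaborolane
Conditions: CuCl (10 mol%), Xantphos (10 mol%), NaOtBu, B2pin2, MeI, THF, rt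
Reagents that add atoms: bis(pinacolato)diboron, CC1(C)OB(OC1(C)C)B1OC(C)(C)C(C)(C)O1; iodomethane, CI
Why: Copper-catalysed alkyne carboboration: syn borylcupration places boron on the terminal carbon and the alkenylcopper is methylated with retention, so CH3 ends cis to boron, which is the (E)-trisubstituted alkene.

Step 3
Reactants: 4 (E)-alkenylboronate; 5 methyl 3-bromo-4-hydroxy-5-methoxybenzoate (methyl 5-bromovanillate)
Product: 6 methyl 3-[(1E)-2,6-dimethylhepta-1,5-dien-1-yl]-4-hydroxy-5-methoxybenzoate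
Conditions: Pd(dppf)Cl2 (5 mol%), K2CO3, dioxane/H2O, 70 °C
Reagents that add atoms: none
Why: Suzuki–Miyaura coupling of an aryl bromide with an alkenylboronate should proceed with retention of alkene geometry and tolerates the free phenol and the ester.

Step 4
Reactants: 6 phenol
Product: 7 methyl 3-[(1E)-2,6-dimethylhepta-1,5-dien-1-yl]-5-methoxy-4-(trifluoromethanesulfonyloxy)benzoate
Conditions: Tf2O, pyridine, CH2Cl2, 0 °C
Reagents that add atoms: trifluoromethanesulfonic anhydride, O=S(=O)(OS(=O)(=O)C(F)(F)F)C(F)(F)F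
Why: O-Triflation of the phenol turns C9–O into a coupling handle that is activated by the para ester.

Step 5
Reactants: 8 3-bromobut-3-en-1-ol
Product: 9 [(3-bromobut-3-en-1-yl)oxy](tert-butyl)dimethylsilane
Conditions: TBSCl, imidazole, CH2Cl2, rt
Reagents that add atoms: tert-butyldimethylsilyl chloride, CC(C)(C)[Si](C)(C)Cl
Why: Standard silylation of a primary alcohol protects the future C3 oxygen.

Step 6
Reactants: 9 vinyl bromide
Product: 10 tert-butyldimethyl{[3-(4,4,5,5-tetramethyl-1,3,2-dioxaborolan-2-yl)but-3-en-1-yl]oxy}silane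
Conditions: PdCl2(PPh3)2 (3 mol%), PPh3, KOPh, B2pin2, toluene, 50 °C
Reagents that add atoms: bis(pinacolato)diboron, CC1(C)OB(OC1(C)C)B1OC(C)(C)C(C)(C)O1
Why: Miyaura borylation of a 1-alkenyl bromide should give the 1,1-disubstituted alkenylboronate, with phenoxide as the base that avoids homocoupling.

Step 7
Reactants: 7 aryl triflate; 10 alkenylboronate
Product: 11 methyl 4-{4-[(tert-butyldimethylsilyl)oxy]but-1-en-2-yl}-3-[(1E)-2,6-dimethylhepta-1,5-dien-1-yl]-5-methoxybenzoate
Conditions: Pd(OAc)2 (5 mol%), SPhos (10 mol%), K3PO4, toluene/H2O (20:1), 80 °C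
Reagents that add atoms: none
Why: Suzuki–Miyaura coupling of a di-ortho-substituted aryl triflate, for which a dialkylbiarylphosphine ligand is suited, installs the C9–C1 bond as a 1,1-disubstituted styrene.

Step 8
Reactants: 11 1,1-disubstituted styrene
Product: 13 methyl 4-[(2R)-4-[(tert-butyldimethylsilyl)oxy]-1-hydroxybutan-2-yl]-3-[(1E)-2,6-dimethylhepta-1,5-dien-1-yl]-5-methoxybenzoate, via primary alkylboronate 12 (not isolated)
Conditions: (IPO)CoCl2 [CoCl2 complex of the (S)-iminopyridine–oxazoline ligand] (5 mol%), NaBHEt3 (10 mol%), HBpin, THF, rt; then NaBO3·4H2O, THF/H2O, rt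
Reagents that add atoms: pinacolborane, CC1(C)OBOC1(C)C (boron held only in 12); sodium perborate, [Na+].[O-]OB=O (hydroxyl oxygen)
Why: Cobalt-hydride-catalysed enantioselective anti-Markovnikov hydroboration of a 1,1-disubstituted aryl alkene sets C1 as (R) by ligand-controlled hydride delivery to the prochiral benzylic carbon; both trisubstituted alkenes should stay inert, and perborate oxidation replaces boron by OH with retention (hydroboration–oxidation).

Step 9
Reactants: 13 primary alcohol
Product: 14 methyl 4-[(2R)-4-[(tert-butyldimethylsilyl)oxy]-1-[(tert-butyldiphenylsilyl)oxy]butan-2-yl]-3-[(1E)-2,6-dimethylhepta-1,5-dien-1-yl]-5-methoxybenzoate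
Conditions: TBDPSCl, imidazole, DMF, rt
Reagents that add atoms: tert-butyldiphenylsilyl chloride, CC(C)(C)[Si](Cl)(c1ccccc1)c1ccccc1
Why: Silylation gives a C20 ether that withstands LiOMe in step 12 and blocks tetrahydrofuran formation from a free C20 alkoxide and the C3 bromide.

Step 10
Reactants: 14 bis-silyl ether
Product: 15 methyl 4-[(2R)-1-[(tert-butyldiphenylsilyl)oxy]-4-hydroxybutan-2-yl]-3-[(1E)-2,6-dimethylhepta-1,5-dien-1-yl]-5-methoxybenzoate
Conditions: PPTS (0.3 equiv), MeOH, rt
Reagents that add atoms: none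
Why: Acid-catalysed methanolysis cleaves the primary TBS ether much faster than the bulkier TBDPS ether (selective desilylation).

Step 11
Reactants: 15 C3 alcohol
Product: 16 methyl 4-[(2R)-4-bromo-1-[(tert-butyldiphenylsilyl)oxy]butan-2-yl]-3-[(1E)-2,6-dimethylhepta-1,5-dien-1-yl]-5-methoxybenzoate
Conditions: CBr4, PPh3, CH2Cl2, 0 °C
Reagents that add atoms: carbon tetrabromide, BrC(Br)(Br)Br
Why: The Appel reaction converts the primary alcohol into the bromide under neutral conditions that leave alkenes, silyl ether and ester alone.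

Step 12
Reactants: 16 bromide-tethered (E)-styrene
Product: 18 methyl (5R,8S)-5-{[(tert-butyldiphenylsilyl)oxy]methyl}-4-methoxy-8-[(2S)-6-methylhept-5-en-2-yl]-5,6,7,8-tetrahydronaphthalene-2-carboxylate, via benzylic alkylcopper 17 (not isolated)
Conditions: Cu(OAc)2 (10 mol%), DTBM-SEGPHOS (11 mol%, the antipode that furnishes (S) at C4 and C11), (MeO)2MeSiH, LiOMe, THF, 40 °C
Reagents that add atoms: none
Why: Proposed new method: the ligated monovalent copper hydride made from Cu(OAc)2 and the silane should add syn across the C4=C11 bond of the (E)-β,β-disubstituted styrene, with copper at the benzylic, less substituted C4 and hydride at C11, to give alkylcopper 17, which then displaces the primary C3 bromide intramolecularly with retention at C4, while LiOMe and the silane return the copper hydride. The closest known reaction type is the copper-hydride-catalysed enantioselective intramolecular hydroalkylation of bromide-tethered β-monosubstituted styrenes (cyclobutanes, cyclopentanes, indanes), together with copper-hydride hydroamination of β,β-disubstituted styrenes, which shows that such trisubstituted styrenes are hydrocuprated; new here are the trisubstituted alkene in the alkylation manifold and a six-membered carbocycle closed through the ortho arm. The ring closes in the 6-exo-tet mode (C4–Cu onto C3–Br; ring atoms C3, C4, C10, C9, C1, C2). C11 is set by the face of hydride delivery (Re face of C11) and C4 by the face taken by copper (Si face of C4), both fixed by the ligand; because addition is syn and alkylation retentive, the (E)-geometry translates into the (4S,11S) pair, and C1 is untouched. The step needs regioselectivity (copper benzylic), chemoselectivity (no reaction at the isolated C14=C15 alkene or the methyl ester, no simple reduction of the C–Br bond) and facial selectivity; benzylic stabilisation of the C–Cu bond, the inertness of unactivated trisubstituted alkenes to this catalyst, the entropic advantage of ring closure and the bulky bisphosphine should secure them.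

Step 13
Reactants: 18 silyl ether
Product: 19 methyl (5R,8S)-5-(hydroxymethyl)-4-methoxy-8-[(2S)-6-methylhept-5-en-2-yl]-5,6,7,8-tetrahydronaphthalene-2-carboxylate
Conditions: TBAF, THF, rt
Reagents that add atoms: none
Why: Fluoride-mediated desilylation frees the C20 alcohol without touching the ester, the alkene or the stereocentres.

Step 14
Reactants: 19 methyl ether methyl ester
Product: 20 (5R,8S)-4-hydroxy-5-(hydroxymethyl)-8-[(2S)-6-methylhept-5-en-2-yl]-5,6,7,8-tetrahydronaphthalene-2-carboxylic acid
Conditions: NaSEt, DMF, 130 °C (degassed); then 1 M HCl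
Reagents that add atoms: none
Why: Thiolate SN2 demethylation removes the methyl groups of both the aryl ether and the ester in one operation and is compatible with the trisubstituted alkene and the benzylic stereocentres.

Step 15
Reactants: 20 dihydroxy acid
Product: 22 (5R,8S)-4-acetoxy-5-(acetoxymethyl)-8-[(2S)-6-methylhept-5-en-2-yl]-5,6,7,8-tetrahydronaphthalene-2-carboxylic acid, via mixed anhydride 21 (not isolated)
Conditions: Ac2O, pyridine, DMAP (cat.), CH2Cl2, rt; then H2O/THF, rt
Reagents that add atoms: acetic anhydride, CC(=O)OC(C)=O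
Why: Acetylation of the phenol and the primary alcohol; the mixed anhydride formed at the carboxyl group should hydrolyse on aqueous treatment much faster than the aryl acetate, leaving the free acid.

**Compound list**
1 | 5-bromo-2-methylpent-2-ene | CC(C)=CCCBr | starting material
2 | lithium acetylide (ethylenediamine complex) | [Li]C#C | starting material
3 | 6-methylhept-5-en-1-yne | C#CCCC=C(C)C | intermediate
4 | (E)-2-(2,6-dimethylhepta-1,5-dien-1-yl)-4,4,5,5-tetramethyl-1,3,2-dioxaborolane | C/C(CCC=C(C)C)=C\B1OC(C)(C)C(C)(C)O1 | intermediate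
5 | methyl 3-bromo-4-hydroxy-5-methoxybenzoate | COC(=O)c1cc(OC)c(O)c(Br)c1 | starting material
6 | methyl 3-[(1E)-2,6-dimethylhepta-1,5-dien-1-yl]-4-hydroxy-5-methoxybenzoate | COC(=O)c1cc(OC)c(O)c(/C=C(\C)CCC=C(C)C)c1 | intermediate
7 | methyl 3-[(1E)-2,6-dimethylhepta-1,5-dien-1-yl]-5-methoxy-4-(trifluoromethanesulfonyloxy)benzoate | COC(=O)c1cc(OC)c(OS(=O)(=O)C(F)(F)F)c(/C=C(\C)CCC=C(C)C)c1 | intermediate
8 | 3-bromobut-3-en-1-ol | C=C(Br)CCO | starting material
9 | [(3-bromobut-3-en-1-yl)oxy](tert-butyl)dimethylsilane | C=C(Br)CCO[Si](C)(C)C(C)(C)C | intermediate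
10 | tert-butyldimethyl{[3-(4,4,5,5-tetramethyl-1,3,2-dioxaborolan-2-yl)but-3-en-1-yl]oxy}silane | C=C(CCO[Si](C)(C)C(C)(C)C)B1OC(C)(C)C(C)(C)O1 | intermediate
11 | methyl 4-{4-[(tert-butyldimethylsilyl)oxy]but-1-en-2-yl}-3-[(1E)-2,6-dimethylhepta-1,5-dien-1-yl]-5-methoxybenzoate | COC(=O)c1cc(OC)c(C(=C)CCO[Si](C)(C)C(C)(C)C)c(/C=C(\C)CCC=C(C)C)c1 | intermediate
12 | methyl 4-[(2R)-4-[(tert-butyldimethylsilyl)oxy]-1-(4,4,5,5-tetramethyl-1,3,2-dioxaborolan-2-yl)butan-2-yl]-3-[(1E)-2,6-dimethylhepta-1,5-dien-1-yl]-5-methoxybenzoate | CC(C)(C)[Si](C)(C)OCC[C@@H](CB1OC(C)(C)C(C)(C)O1)c1c(OC)cc(C(=O)OC)cc1/C=C(\C)CCC=C(C)C | intermediate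
13 | methyl 4-[(2R)-4-[(tert-butyldimethylsilyl)oxy]-1-hydroxybutan-2-yl]-3-[(1E)-2,6-dimethylhepta-1,5-dien-1-yl]-5-methoxybenzoate | CC(C)(C)[Si](C)(C)OCC[C@@H](CO)c1c(OC)cc(C(=O)OC)cc1/C=C(\C)CCC=C(C)C | intermediate
14 | methyl 4-[(2R)-4-[(tert-butyldimethylsilyl)oxy]-1-[(tert-butyldiphenylsilyl)oxy]butan-2-yl]-3-[(1E)-2,6-dimethylhepta-1,5-dien-1-yl]-5-methoxybenzoate | CC(C)(C)[Si](C)(C)OCC[C@@H](CO[Si](c1ccccc1)(c1ccccc1)C(C)(C)C)c1c(OC)cc(C(=O)OC)cc1/C=C(\C)CCC=C(C)C | intermediate
15 | methyl 4-[(2R)-1-[(tert-butyldiphenylsilyl)oxy]-4-hydroxybutan-2-yl]-3-[(1E)-2,6-dimethylhepta-1,5-dien-1-yl]-5-methoxybenzoate | OCC[C@@H](CO[Si](c1ccccc1)(c1ccccc1)C(C)(C)C)c1c(OC)cc(C(=O)OC)cc1/C=C(\C)CCC=C(C)C | intermediate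
16 | methyl 4-[(2R)-4-bromo-1-[(tert-butyldiphenylsilyl)oxy]butan-2-yl]-3-[(1E)-2,6-dimethylhepta-1,5-dien-1-yl]-5-methoxybenzoate | BrCC[C@@H](CO[Si](c1ccccc1)(c1ccccc1)C(C)(C)C)c1c(OC)cc(C(=O)OC)cc1/C=C(\C)CCC=C(C)C | intermediate
17 | benzylic alkylcopper from 16: copper on C4, new C11–H with C11 (S), bisphosphine ligand omitted in the SMILES | BrCC[C@@H](CO[Si](c1ccccc1)(c1ccccc1)C(C)(C)C)c1c(OC)cc(C(=O)OC)cc1[C@@H]([Cu])[C@@H](C)CCC=C(C)C | intermediate
18 | methyl (5R,8S)-5-{[(tert-butyldiphenylsilyl)oxy]methyl}-4-methoxy-8-[(2S)-6-methylhept-5-en-2-yl]-5,6,7,8-tetrahydronaphthalene-2-carboxylate | CC(C)(C)[Si](c1ccccc1)(c1ccccc1)OC[C@@H]1CC[C@@H]([C@@H](C)CCC=C(C)C)c2cc(C(=O)OC)cc(OC)c21 | intermediate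
19 | methyl (5R,8S)-5-(hydroxymethyl)-4-methoxy-8-[(2S)-6-methylhept-5-en-2-yl]-5,6,7,8-tetrahydronaphthalene-2-carboxylate | OC[C@@H]1CC[C@@H]([C@@H](C)CCC=C(C)C)c2cc(C(=O)OC)cc(OC)c21 | intermediate
20 | (5R,8S)-4-hydroxy-5-(hydroxymethyl)-8-[(2S)-6-methylhept-5-en-2-yl]-5,6,7,8-tetrahydronaphthalene-2-carboxylic acid | OC[C@@H]1CC[C@@H]([C@@H](C)CCC=C(C)C)c2cc(C(=O)O)cc(O)c21 | intermediate
21 | acetic (5R,8S)-4-acetoxy-5-(acetoxymethyl)-8-[(2S)-6-methylhept-5-en-2-yl]-5,6,7,8-tetrahydronaphthalene-2-carboxylic anhydride | CC(=O)OC[C@@H]1CC[C@@H]([C@@H](C)CCC=C(C)C)c2cc(C(=O)OC(C)=O)cc(OC(C)=O)c21 | intermediate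
22 | (5R,8S)-4-acetoxy-5-(acetoxymethyl)-8-[(2S)-6-methylhept-5-en-2-yl]-5,6,7,8-tetrahydronaphthalene-2-carboxylic acid | CC(=O)OC[C@@H]1CC[C@@H]([C@@H](C)CCC=C(C)C)c2cc(C(=O)O)cc(OC(C)=O)c21 | target

**Step count:** 15 steps in total; longest linear sequence 13 steps (steps 1–4 and 7–15).

**Steps most likely to fail**

Step 12 (Proposed new method). Hydrocupration of the twisted, ortho-substituted β,β-disubstituted styrene may be slower than reduction of the C–Br bond by the copper hydride, or the facial selectivity may be eroded by a mismatch with C1. Fallback with known chemistry, setting out from 16 and returning at 18: a tin-hydride radical chain (Bu3SnH added slowly, AIBN, benzene, 80 °C). The primary C3 radical closes 6-exo-trig onto C4, the less substituted alkene carbon, and the tertiary C11 radical takes hydrogen from the stannane. No new compound arises (F0). Stereocontrol at C4 and C11 then rests on the substrate alone, so 18 would have to be separated from its C4/C11 isomers by preparative chromatography.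

Step 8. The di-ortho-substituted aryl group twists the alkene out of conjugation, which may lower both the rate and the enantiofacial discrimination of the hydroboration. Fallback (auxiliary control instead of catalyst control), setting out from 7 and returning at 13:
- Palladium-catalysed coupling of 7 with the Reformatsky reagent BrZnCH2CO2CH2CH2SiMe3 (Pd2(dba)3, XPhos, THF, 60 °C) gives the 2-(trimethylsilyl)ethyl arylacetate F1.
- TBAF in THF frees the arylacetic acid F2.
- Pivaloyl chloride/Et3N, then the lithium salt of (R)-4-benzyl-1,3-oxazolidin-2-one, gives the N-acyl oxazolidinone F3.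
- Evans alkylation (NaHMDS, THF, −78 °C, then 2-[(tert-butyldimethylsilyl)oxy]ethyl triflate) takes place on the enolate face away from the benzyl group and gives the (2R)-alkylated imide F4.
- LiBH4 in THF/MeOH at 0 °C removes the auxiliary reductively and delivers 13.

Step 7. Oxidative addition and transmetalation at the di-ortho-substituted triflate may be slow, so that protodeboronation of the 1,1-disubstituted alkenylboronate and hydrolysis of the triflate compete. Fallback with reversed polarity, setting out from 7 and returning at 11: Miyaura borylation of 7 (Pd(OAc)2, SPhos, B2pin2, KOAc, dioxane, 90 °C) gives the arylboronate F5, which is coupled with vinyl bromide 9 (Pd(dppf)Cl2, K2CO3, dioxane/H2O, 80 °C) to give 11.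

**Further compounds**
F0 | step 12 | none | none
F1 | step 8 | 2-(trimethylsilyl)ethyl 2-{2-[(1E)-2,6-dimethylhepta-1,5-dien-1-yl]-6-methoxy-4-(methoxycarbonyl)phenyl}acetate | C[Si](C)(C)CCOC(=O)Cc1c(OC)cc(C(=O)OC)cc1/C=C(\C)CCC=C(C)C
F2 | step 8 | 2-{2-[(1E)-2,6-dimethylhepta-1,5-dien-1-yl]-6-methoxy-4-(methoxycarbonyl)phenyl}acetic acid | OC(=O)Cc1c(OC)cc(C(=O)OC)cc1/C=C(\C)CCC=C(C)C
F3 | step 8 | methyl 4-{2-[(4R)-4-benzyl-2-oxo-1,3-oxazolidin-3-yl]-2-oxoethyl}-3-[(1E)-2,6-dimethylhepta-1,5-dien-1-yl]-5-methoxybenzoate | O=C(Cc1c(OC)cc(C(=O)OC)cc1/C=C(\C)CCC=C(C)C)N1[C@H](Cc2ccccc2)COC1=O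
F4 | step 8 | methyl 4-{(2R)-1-[(4R)-4-benzyl-2-oxo-1,3-oxazolidin-3-yl]-4-[(tert-butyldimethylsilyl)oxy]-1-oxobutan-2-yl}-3-[(1E)-2,6-dimethylhepta-1,5-dien-1-yl]-5-methoxybenzoate | CC(C)(C)[Si](C)(C)OCC[C@@H](C(=O)N1[C@H](Cc2ccccc2)COC1=O)c1c(OC)cc(C(=O)OC)cc1/C=C(\C)CCC=C(C)C
F5 | step 7 | methyl 3-[(1E)-2,6-dimethylhepta-1,5-dien-1-yl]-5-methoxy-4-(4,4,5,5-tetramethyl-1,3,2-dioxaborolan-2-yl)benzoate | COC(=O)c1cc(OC)c(B2OC(C)(C)C(C)(C)O2)c(/C=C(\C)CCC=C(C)C)c1
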